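The constants used here were drawn at random within sensible limits; no experiment stands behind them.

Should the next run be charged as delta, or does zeta's nucleophile already carry the electrophile far enough in the time given?

the same everywhere: electrophile 0.80 M; time 5.0 min
- zeta: nucleophile 0.800 M
- delta: nucleophile 1.20 M

    crystals ⇌ acid set free, rate k1*(cs1 - [acid set free]) while solid is left; crystals form when [acid set free] > cs1 (cs1 = 10 mM, k1 = 21 min⁻¹)
    electrophile + target → side product (k2 = 2.4 L mol⁻¹ min⁻¹)
    electrophile + nucleophile → acid set free + target (k3 = 0.39 L mol⁻¹ min⁻¹)
    nucleophile + acid set free ⇌ protonated nucleophile, settled at all times (K4 = 14 L mol⁻¹)

- part of the electrophile that has reacted at the end, zeta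
- part of the electrophile that has reacted at the end, delta
- what raising the concentration of nucleophile from its lowest to its highest value here does to the part of the electrophile that has reacted (changes below 5 percentage points count as none) (it falls / it rises / no change)

- in percentages every species weighs as the electrophile in it: one side product counts as two
- for acid set free the crystals are counted in
- as a solid, counted per litre of solution: crystals
- run time (zeta): 5.0 min

The end state comes first. Each nucleophile consumed gives one target, and target takes a second electrophile into side product. In zeta, at the concentrations charged, the half-life of target by the step that forms side product, 0.36 min, is shorter than the 2.2 min of electrophile by the step that forms target, so the reckoning lets target stand at its steady level and counts two electrophile per nucleophile consumed.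

The reserve, the charge of nucleophile minus what that demand takes, is 0.400 M in zeta and 0.800 M in delta. It is positive in both, so electrophile is the limiting reagent there.

Speed comes next. The reckoning takes c(acid set free) at 10 mM while crystals form, so 0.140 protonated nucleophile stands beside each free one. This gives the clearing constant, two times k3 divided by one plus K4 times cs1, 0.684 L mol⁻¹ min⁻¹: the rate of loss of electrophile, per electrophile, per mole per litre of nucleophile not yet consumed.

Integrated, the ratio of c(electrophile) to unconsumed nucleophile falls by the factor exp(−clearing constant × reserve × time). That gives 85.4% reacted in zeta and 95.6% in delta. The extra nucleophile buys 10 percentage points, more than the 5 points that counts, so the reckoning chooses delta.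

The forecast gives 85% (78% to 91%) for zeta and 95% (90% to 98%) for delta, slightly below the reckoning there. Its verdict is it rises, and it points to “the fast follow-up reaction with target”.

The simulation gives 82.8% for zeta and 93.8% for delta, and with more nucleophile it rises by 11 points, so delta stands as the charge. That gap belongs to the charge of nucleophile: delta set back to the nucleophile of zeta reaches 82.8% instead of 93.8%. The neighbour of delta with 0.30 M of nucleophile has a reserve of −0.100 M, so on the count of two electrophile per nucleophile, nucleophile is its limiting reagent, and 0.684 L mol⁻¹ min⁻¹ gives 46.5% reacted. That flask gives 44.9%.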